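## The problem

Compound 28 is a daucane: a cyclopentane (C1–C5) fused trans through the C1–C5 bond to a cycloheptane (C1, C5–C10), with a quaternary methyl-bearing C1, a methine C5 and a tertiary isopropyl carbinol at C4. Six stereocentres must be set (C1, C4, C5, C6, C8, C9). C4 can be bought, but it then has to control the quaternary C1 across C5, and C5 must be fixed while it is still epimerisable. Once both are in place the angular C1 methyl marks the β face of the seven-membered ring; the oxygens on C6, C8 and C9 all lie on the opposite (α) face, so these three centres can be relayed from the ring fusion. The four contiguous oxidised carbons C6–C9 carry an aryl ester, a ketone, a tertiary and a secondary alcohol, so the two secondary oxygens (C6 acylated, C9 free) must be told apart and C7 oxidised beside them. The finished array is fragile: C6 is an epimerisable α-acyloxy ketone centre, C8 a tertiary α-ketol, the C9 hydroxyl is β to the ketone (retro-aldol), and the phenolic ester can migrate or cleave. Base is therefore excluded once the C7 ketone exists, and the tertiary C4 carbinol rules out strong acid. The feature that opens the structure is the cis-1,4 relation of the C6 and C9 oxygens across C7–C8 inside the seven-membered ring: it is the imprint of an endoperoxide on a C6=C7–C8=C9 diene that the ring holds s-cis, and the C7=C8 alkene left behind sits exactly where the last two oxygens are needed.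

## Retrosynthesis

**Protecting groups (28 ⇐ 27 ⇐ 26).** Only O–CH2Ph and O–Si bonds are cut. The phenol is carried as a benzyl ether so that the acyl donor 22 is a purchasable acid chloride and the last step is a neutral hydrogenolysis. The C4 and C9 silyl ethers of 26 fall together under buffered fluoride. Both steps must leave the α-acyloxy ketone untouched, which excludes basic deprotection.

**C7 ketone and C8 carbinol (26 ⇐ 25 ⇐ 24 ⇐ 23).** The ketone is traced to the C7 carbinol of 25. The C8–O bond of 25 is then cut back to the 7β,8β-epoxide 24, and both epoxide C–O bonds back to alkene 23. The tertiary C8 is the carbon at which a trisubstituted epoxide opens under acid, with inversion. An epoxide on the β face, the face a peracid should take when both allylic oxygens of 23 are capped and point α, therefore delivers the C8 hydroxyl α and leaves on C7 the only oxidisable hydroxyl. The neighbouring options are weaker: a hydroxyl-directed α-epoxide would have to be opened at the secondary C7 against its normal regiochemistry, and osmylation would come anti to the allylic oxygens and give the C8 epimer. The forward steps need β-face selectivity, opening at C8, and no interference from the C6 ester.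

**Telling C6 and C9 apart (23 ⇐ 21 + 22 ⇐ 20).** The ester C–O bond and the C9 O–Si bond are cut to give ene-diol 20. The C6 hydroxyl is flanked by C5, which sits between the two fully substituted carbons C1 and C4; the C9 hydroxyl is flanked by a methylene. Silylation should therefore go to C9 first and leave C6 for 22. The forward reaction must show this site selectivity.

**Key disconnection (20 ⇐ 19 ⇐ 17 + 18).** The O–O bond of endoperoxide 19 is re-formed and the C6–O and C9–O bonds are cut together, giving diene 17 and oxygen 18. This removes two stereocentres and both secondary oxygens in one transform, and the cis relation is guaranteed by the suprafacial cycloaddition. Diene 17 is a hydrocarbon apart from the C4 silyl ether and carries only C1, C4 and C5. The forward reaction needs attack on the α face and cycloaddition in preference to the ene reaction.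

**C8 methyl (17 ⇐ 15 + 16 ⇐ 13).** The C8–CH3 bond is cut to dienyl triflate 15 and methylmagnesium bromide 16, and 15 is traced to enone 13 by way of its cross-conjugated enolate. Adding methyl to the ketone and dehydrating would be equally short, but it leaves the position of the new double bond open (endocyclic C8=C9 against exocyclic). The triflate fixes both double bonds of 17 by construction.

**Seven-membered ring (13 ⇐ 12 ⇐ 11 ⇐ 9 + 10).** The C6=C7 bond is cut by a metathesis transform to diene-ol 11, and the C7–C8 bond to aldehyde 9 and vinylmagnesium bromide 10. Closing the ring by aldol or phosphonate condensation onto a C6 aldehyde would run in base, where C5 epimerises and a five-membered ring can form instead. Metathesis is neutral, and C5 is already locked as a vinyl-bearing centre. Precursor 9 is monocyclic.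

**Side-arm adjustments (9 ⇐ 8 ⇐ 7).** The C9–C10–C8 aldehyde is masked as the dioxolane of 8, and the C5 vinyl group is traced to the formyl group of 7 by methylenation. Neither transform touches a stereocentre.

**Quaternary C1 (7 ⇐ 4 + 5).** The C1–C10 bond is cut by a conjugate-addition transform to enal 4 and Grignard reagent 5, which brings C10, C9 and C8. C1 must be formed anti to the C4 silyloxy group; C5 is then set by equilibration of the formyl group trans to both the C4 isopropyl group and the new chain.

**Cyclopentene (4 ⇐ 2 ⇐ 1).** The C1–C5 bond is cut by an aldol-condensation transform, and C1 and C6 are reconnected as the ring alkene of silyl ether 2, which comes from (S)-terpinen-4-ol 1. All ten skeletal carbons of the five-membered ring, its methyl, its isopropyl group, C6 and the C4 stereocentre thus come from one purchasable terpene.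

## Roads not taken

**Alternative 1: Claisen ring expansion.** The cut is the C7–C8 bond, with a C5–O bond re-formed: the cycloheptenone A2 is traced to the bicyclic allyl vinyl ether A1, whose ether oxygen joins C5 and C9. Heating A1 should form C7–C8, break C5–O and turn the oxolane into the carbocycle with a C9 ketone and a C5=C6 alkene.
- Merits: the key step makes a carbon–carbon bond and the seven-membered ring without reagents, and the C9 oxygen arrives with the ring. In this respect it is better than the chosen key step, which forms no carbon–carbon bond and leaves ring closure to a separate metathesis (step 7).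
- Weak points for this target: A2 has nothing at C4 (no isopropyl, no hydroxyl), its C8 methyl centre is uncontrolled, and oxygen is present only at C9. C6, C7 and C8 would have to be oxidised one at a time, C5 reduced with control of the ring fusion, and C4 built into a quaternary carbinol late. A1 itself needs a tertiary ether at a ring-fusion carbon.
- Comparison: against the better skeletal economy of this road the chosen plan sets two C–O bonds and two stereocentres in one step with a guaranteed cis relation, and C4 taken from the chiral pool.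

**Alternative 2: carbenoid C–H insertion from citronellol.** The cut is the C1–C5 bond: cyclopentanone A5 is traced to the α-diazo-β-keto ester A4, made from (S)-citronellol A3. With Rh2(OAc)4 the carbenoid at C5 should insert into the tertiary C1–H bond with retention.
- Merits: the quaternary C1 is transferred from a purchased stereocentre and does not depend on any facial selectivity. This is better than the chosen plan exactly where that plan is weakest (step 3).
- Weak points for this target: A5 is only the five-membered ring. C4 is the ketone of a β-keto ester, so the isopropyl group would have to add to an enolisable, hindered carbonyl with control relative to a C1 whose two substituents differ little in size. The whole seven-membered ring and all four of its oxygen functions remain to be made.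
- Comparison: the chosen plan buys C4, where this road must create it, and covers its risk at C1 with a fallback that moves control to a reagent-set carbinol.

**Alternative 3: ketone–aldehyde pinacol closure.** The cut is the C8–C9 bond: diol A7 is traced to keto aldehyde A6. SmI2 should couple the C9 aldehyde with the C8 methyl ketone, close the ring and set both carbinol centres as the cis-diol.
- Merits: one step closes the ring, forms a carbon–carbon bond and delivers C8 and C9 at their final oxidation level with C6 and C7 already oxygenated. The end-game after cyclisation would be shorter than the one chosen here.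
- Weak points for this target: A6 needs the C6 and C7 stereocentres installed on an open chain next to the congested C5, with no ring to guide them. The C8 ketone carries an α-silyloxy group, which divalent samarium tends to cleave reductively. The cis-diol preference of pinacol cyclisations weakens in seven-membered rings, and the α face must be chosen as well. The C6 benzyl ether must later be exchanged for the aryl ester.
- Comparison: the chosen plan sets against the shorter end-game a far simpler cyclisation substrate (hydrocarbon diene 17) and stereocontrol that comes from a concerted addition to a rigid ring.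

Key step: step 11

Remark on the chemistry (assumption): (S)-terpinen-4-ol of high enantiomeric purity is taken as purchasable. Atoms carry the daucane numbers C1–C10 throughout (C15 is the methyl on C1, C14 the methyl on C8, the isopropyl group is on C4). β is the face of the C1 methyl and α the opposite face. All compounds from 7 onward have 1β-methyl, 5α-H, 4β-silyloxy (or hydroxy) and 4α-isopropyl.

## Route

Step 1
Reactants: 1 (S)-terpinen-4-ol
Product: 2 (S)-terpinen-4-ol triethylsilyl ether
Conditions: Et3SiOTf, 2,6-lutidine, CH2Cl2, 0 °C → rt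
Reagents that add atoms: triethylsilyl trifluoromethanesulfonate, CC[Si](CC)(CC)OS(=O)(=O)C(F)(F)F
Why: Silyl ether formation on a hindered tertiary alcohol with a silyl triflate; C4 is untouched, and the ether blocks retro-aldol and dehydration in step 2 and later serves as the β-face shield.

Step 2
Reactants: 2 (S)-terpinen-4-ol triethylsilyl ether
Product: 4 (R)-5-isopropyl-2-methyl-5-(triethylsilyloxy)cyclopent-1-ene-1-carbaldehyde, via keto aldehyde 3 (not isolated)
Conditions: O3, CH2Cl2, −78 °C; Me2S, −78 °C → rt; then piperidine (cat.), AcOH (cat.), toluene, 70 °C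
Reagents that add atoms: ozone, [O-][O+]=O
Why: Ozonolysis with reductive work-up opens the ring alkene to the 6-oxoheptanal 3; amine-catalysed intramolecular aldol condensation (aldehyde enamine onto the methyl ketone, five-membered closure, dehydration) gives the cyclopentene carbaldehyde, a ring contraction well established for 6-oxoheptanals. No stereocentre is formed.

Step 3
Reactants: 4 (R)-5-isopropyl-2-methyl-5-(triethylsilyloxy)cyclopent-1-ene-1-carbaldehyde, 5 [2-(1,3-dioxolan-2-yl)ethyl]magnesium bromide
Product: 7 1α-[2-(1,3-dioxolan-2-yl)ethyl]-4α-isopropyl-1β-methyl-4β-(triethylsilyloxy)cyclopentane-5β-carbaldehyde, via trimethylsilyl enol ether 6 (not isolated)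
Conditions: CuBr·SMe2 (20 mol %), Me3SiCl, THF, −78 → −40 °C; then K2CO3, MeOH, 0 °C → rt
Reagents that add atoms: chlorotrimethylsilane, C[Si](C)(C)Cl (its silicon is carried by 6 only and is lost again before 7)
Why: Copper-catalysed, silyl chloride-accelerated conjugate addition of a Grignard reagent to a β,β-disubstituted enal creates the quaternary C1; addition is expected on the α face, anti to the silyloxy group, whose triethylsilyl residue lies over the ring while the isopropyl group can turn its C–H inward. Carbonate in methanol cleaves the silyl enol ether and equilibrates C5 to the epimer with the formyl group trans to both the isopropyl group and the new chain.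

Step 4
Reactants: 7 1α-[2-(1,3-dioxolan-2-yl)ethyl]-4α-isopropyl-1β-methyl-4β-(triethylsilyloxy)cyclopentane-5β-carbaldehyde
Product: 8 1α-[2-(1,3-dioxolan-2-yl)ethyl]-4α-isopropyl-1β-methyl-4β-(triethylsilyloxy)-5β-vinylcyclopentane
Conditions: Ph3PCH3Br, KOtBu, THF, 0 °C → rt
Reagents that add atoms: methyltriphenylphosphonium bromide, C[P+](c1ccccc1)(c1ccccc1)c1ccccc1.[Br-]
Why: Wittig methylenation of a hindered aldehyde; C5 is already at its thermodynamic configuration, and turning formyl into vinyl ends its epimerisability.

Step 5
Reactants: 8 1α-[2-(1,3-dioxolan-2-yl)ethyl]-4α-isopropyl-1β-methyl-4β-(triethylsilyloxy)-5β-vinylcyclopentane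
Product: 9 3-[4α-isopropyl-1β-methyl-4β-(triethylsilyloxy)-5β-vinylcyclopent-1α-yl]propanal
Conditions: PPTS (cat.), acetone/H2O, 55 °C
Reagents that add atoms: water, O
Why: Acid-catalysed acetal hydrolysis; the weak pyridinium acid should spare the hindered tertiary silyl ether, and no stereocentre is involved.

Step 6
Reactants: 9 3-[4α-isopropyl-1β-methyl-4β-(triethylsilyloxy)-5β-vinylcyclopent-1α-yl]propanal, 10 vinylmagnesium bromide
Product: 11 5-[4α-isopropyl-1β-methyl-4β-(triethylsilyloxy)-5β-vinylcyclopent-1α-yl]pent-1-en-3-ol (both C8 epimers)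
Conditions: THF, −78 → 0 °C; aq. NH4Cl
Reagents that add atoms: none
Why: Grignard 1,2-addition to an aldehyde brings in C7; the new C8 carbinol centre is formed without control and is removed by oxidation in step 8.

Step 7
Reactants: 11 5-[4α-isopropyl-1β-methyl-4β-(triethylsilyloxy)-5β-vinylcyclopent-1α-yl]pent-1-en-3-ol
Product: 12 4β-(triethylsilyloxy)-14-nordauc-6-en-8-ol (trans-fused; both C8 epimers)
Conditions: second-generation Grubbs catalyst [(H2IMes)(PCy3)Cl2Ru=CHPh, 5 mol %], CH2Cl2, 40 °C
Reagents that add atoms: none
Why: Ring-closing metathesis forms C6=C7 and the seven-membered ring with loss of ethylene; the catalyst should load on the unhindered allylic-alcohol olefin and close onto the hindered C5 vinyl group, and the trans fusion is already fixed by C1 and C5.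

Step 8
Reactants: 12 4β-(triethylsilyloxy)-14-nordauc-6-en-8-ol
Product: 13 4β-(triethylsilyloxy)-14-nordauc-6-en-8-one
Conditions: Dess–Martin periodinane, NaHCO3, CH2Cl2, rt
Reagents that add atoms: none
Why: Periodinane oxidation of a secondary allylic alcohol to the enone; both C8 epimers converge.

Step 9
Reactants: 13 4β-(triethylsilyloxy)-14-nordauc-6-en-8-one
Product: 15 4β-(triethylsilyloxy)-14-nordauca-6,8-dien-8-yl trifluoromethanesulfonate, via potassium dienolate 14 (not isolated)
Conditions: KN(SiMe3)2, THF, −78 °C; PhNTf2, −78 → 0 °C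
Reagents that add atoms: N-phenyl-bis(trifluoromethanesulfonimide), O=S(=O)(N(c1ccccc1)S(=O)(=O)C(F)(F)F)C(F)(F)F
Why: Kinetic α′-deprotonation of the enone at the unhindered C9 methylene gives the cross-conjugated enolate, and O-triflation fixes the C8=C9 bond; the γ-hydrogen at C5 is tertiary and should not compete at low temperature.

Step 10
Reactants: 15 4β-(triethylsilyloxy)-14-nordauca-6,8-dien-8-yl trifluoromethanesulfonate, 16 methylmagnesium bromide
Product: 17 4β-(triethylsilyloxy)dauca-6,8-diene
Conditions: Fe(acac)3 (5 mol %), THF/NMP, −30 → 0 °C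
Reagents that add atoms: none
Why: Iron-catalysed cross-coupling of an alkenyl triflate with a Grignard reagent installs the C8 methyl with both double bonds held in place.

Step 11
Reactants: 17 4β-(triethylsilyloxy)dauca-6,8-diene, 18 oxygen
Product: 19 6α,9α-epidioxy-4β-(triethylsilyloxy)dauc-7-ene
Conditions: O2, 5,10,15,20-tetraphenylporphyrin (cat.), hν (visible), CH2Cl2, −30 °C
Reagents that add atoms: none
Why: Energy transfer from the photoexcited porphyrin converts O2 into singlet oxygen, which adds suprafacially across C6 and C9 of the ring-held s-cis diene in a concerted [4+2] cycloaddition, forming both C–O bonds and leaving the C7=C8 alkene. The closest known reaction is the photooxygenation of cyclohepta-1,3-dienes to 6,7-dioxabicyclo[3.2.2]non-8-enes. The new six-membered 1,2-dioxine ring (C6–O–O–C9–C8=C7) is closed by the cycloaddition itself, both bonds at once. C6 and C9 are necessarily cis to each other because the addition is suprafacial on the diene. Their configuration relative to the ring fusion is decided by the face of attack: the angular C1 methyl is 1,3 to both diene termini on the β face and the C4 silyloxy group lies on the same face next to C6, so oxygen should enter from the α face past the C5 hydrogen. The step needs this facial selectivity and cycloaddition in preference to the ene reaction; the latter is favoured by the cisoid diene in the seven-membered ring and by low temperature in a non-polar solvent.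

Step 12
Reactants: 19 6α,9α-epidioxy-4β-(triethylsilyloxy)dauc-7-ene
Product: 20 4β-(triethylsilyloxy)dauc-7-ene-6α,9α-diol
Conditions: Zn, AcOH, CH2Cl2, 0 °C → rt
Reagents that add atoms: none
Why: Reductive cleavage of the weak O–O bond; neither C–O bond is broken, so the cis-6α,9α-diol is released with both configurations retained and the alkene intact.

Step 13
Reactants: 20 4β-(triethylsilyloxy)dauc-7-ene-6α,9α-diol
Product: 21 9α-(tert-butyldimethylsilyloxy)-4β-(triethylsilyloxy)dauc-7-en-6α-ol
Conditions: tBuMe2SiCl (1.1 equiv), imidazole, DMF, −20 → 0 °C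
Reagents that add atoms: tert-butyldimethylsilyl chloride, CC(C)(C)[Si](C)(C)Cl
Why: Site-selective silylation of the less hindered allylic alcohol: C9 is flanked by the C10 methylene, whereas C6 is flanked by C5 between two fully substituted carbons.

Step 14
Reactants: 21 9α-(tert-butyldimethylsilyloxy)-4β-(triethylsilyloxy)dauc-7-en-6α-ol, 22 4-(benzyloxy)benzoyl chloride
Product: 23 9α-(tert-butyldimethylsilyloxy)-4β-(triethylsilyloxy)dauc-7-en-6α-yl 4-(benzyloxy)benzoate
Conditions: Et3N, DMAP (cat.), CH2Cl2, rt
Reagents that add atoms: none
Why: Nucleophile-catalysed acylation of the remaining hindered secondary alcohol with an acid chloride; the C6–O bond is not broken, so the configuration is retained.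

Step 15
Reactants: 23 9α-(tert-butyldimethylsilyloxy)-4β-(triethylsilyloxy)dauc-7-en-6α-yl 4-(benzyloxy)benzoate
Product: 24 9α-(tert-butyldimethylsilyloxy)-7β,8β-epoxy-4β-(triethylsilyloxy)daucan-6α-yl 4-(benzyloxy)benzoate
Conditions: mCPBA, NaHCO3, CH2Cl2, 0 °C
Reagents that add atoms: 3-chloroperoxybenzoic acid, OOC(=O)c1cccc(Cl)c1
Why: Peracid (Prilezhaev) epoxidation of the trisubstituted alkene; with both allylic oxygens capped and on the α face, the reagent should approach anti to them and place the epoxide on the β face.

Step 16
Reactants: 24 9α-(tert-butyldimethylsilyloxy)-7β,8β-epoxy-4β-(triethylsilyloxy)daucan-6α-yl 4-(benzyloxy)benzoate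
Product: 25 9α-(tert-butyldimethylsilyloxy)-7β,8α-dihydroxy-4β-(triethylsilyloxy)daucan-6α-yl 4-(benzyloxy)benzoate
Conditions: HClO4 (cat.), THF/H2O, 0 °C
Reagents that add atoms: water, O
Why: Acid-catalysed hydrolysis of a trisubstituted epoxide: water attacks the tertiary C8, the carbon that best carries positive charge, from the α face anti to the epoxide oxygen (inversion), so C8 ends with hydroxyl α and methyl β while the epoxide oxygen stays on C7.

Step 17
Reactants: 25 9α-(tert-butyldimethylsilyloxy)-7β,8α-dihydroxy-4β-(triethylsilyloxy)daucan-6α-yl 4-(benzyloxy)benzoate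
Product: 26 9α-(tert-butyldimethylsilyloxy)-8α-hydroxy-7-oxo-4β-(triethylsilyloxy)daucan-6α-yl 4-(benzyloxy)benzoate
Conditions: Dess–Martin periodinane, NaHCO3, CH2Cl2, 0 °C → rt
Reagents that add atoms: none
Why: Periodinane oxidation of the only secondary hydroxyl; the tertiary C8 hydroxyl cannot be oxidised, and the buffered, non-basic conditions protect the C6 centre.

Step 18
Reactants: 26 9α-(tert-butyldimethylsilyloxy)-8α-hydroxy-7-oxo-4β-(triethylsilyloxy)daucan-6α-yl 4-(benzyloxy)benzoate
Product: 27 4β,8α,9α-trihydroxy-7-oxodaucan-6α-yl 4-(benzyloxy)benzoate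
Conditions: HF·pyridine, pyridine, THF, 0 °C → rt
Reagents that add atoms: none
Why: Fluoride-mediated cleavage of both silyl ethers under weakly acidic conditions that avoid retro-aldol cleavage, C6 epimerisation and acyl migration.

Step 19
Reactants: 27 4β,8α,9α-trihydroxy-7-oxodaucan-6α-yl 4-(benzyloxy)benzoate
Product: 28 4β,8α,9α-trihydroxy-7-oxodaucan-6α-yl 4-hydroxybenzoate (CNP0241001.1)
Conditions: H2 (1 atm), 10% Pd/C, EtOAc, rt
Reagents that add atoms: none
Why: Catalytic hydrogenolysis of the aryl benzyl ether under neutral conditions; ketone, ester and alcohols should be unaffected.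

## Compound list

1 | (S)-terpinen-4-ol | CC(C)[C@]1(O)CCC(C)=CC1 | starting material
2 | (S)-terpinen-4-ol triethylsilyl ether | CC(C)[C@]1(O[Si](CC)(CC)CC)CCC(C)=CC1 | intermediate
3 | (S)-3-isopropyl-6-oxo-3-(triethylsilyloxy)heptanal (keto aldehyde) | CC(C)[C@](CC=O)(O[Si](CC)(CC)CC)CCC(C)=O | intermediate (not isolated)
4 | (R)-5-isopropyl-2-methyl-5-(triethylsilyloxy)cyclopent-1-ene-1-carbaldehyde | CC(C)[C@]1(O[Si](CC)(CC)CC)CCC(C)=C1C=O | intermediate
5 | [2-(1,3-dioxolan-2-yl)ethyl]magnesium bromide | Br[Mg]CCC1OCCO1 | starting material
6 | trimethylsilyl enol ether of 7 (C5=C6–OSiMe3, enol ether geometry not defined) | CC(C)[C@]1(O[Si](CC)(CC)CC)CC[C@](C)(CCC2OCCO2)C1=CO[Si](C)(C)C | intermediate (not isolated)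
7 | 1α-[2-(1,3-dioxolan-2-yl)ethyl]-4α-isopropyl-1β-methyl-4β-(triethylsilyloxy)cyclopentane-5β-carbaldehyde | CC(C)[C@]1(O[Si](CC)(CC)CC)CC[C@](C)(CCC2OCCO2)[C@H]1C=O | intermediate
8 | 1α-[2-(1,3-dioxolan-2-yl)ethyl]-4α-isopropyl-1β-methyl-4β-(triethylsilyloxy)-5β-vinylcyclopentane | CC(C)[C@]1(O[Si](CC)(CC)CC)CC[C@](C)(CCC2OCCO2)[C@H]1C=C | intermediate
9 | 3-[4α-isopropyl-1β-methyl-4β-(triethylsilyloxy)-5β-vinylcyclopent-1α-yl]propanal | CC(C)[C@]1(O[Si](CC)(CC)CC)CC[C@](C)(CCC=O)[C@H]1C=C | intermediate
10 | vinylmagnesium bromide | C=C[Mg]Br | starting material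
11 | 5-[4α-isopropyl-1β-methyl-4β-(triethylsilyloxy)-5β-vinylcyclopent-1α-yl]pent-1-en-3-ol (C8 epimers) | CC(C)[C@]1(O[Si](CC)(CC)CC)CC[C@](C)(CCC(O)C=C)[C@H]1C=C | intermediate
12 | 4β-(triethylsilyloxy)-14-nordauc-6-en-8-ol (C8 epimers) | CC(C)[C@]1(O[Si](CC)(CC)CC)CC[C@]2(C)CCC(O)C=C[C@H]21 | intermediate
13 | 4β-(triethylsilyloxy)-14-nordauc-6-en-8-one | CC(C)[C@]1(O[Si](CC)(CC)CC)CC[C@]2(C)CCC(=O)C=C[C@H]21 | intermediate
14 | potassium 4β-(triethylsilyloxy)-14-nordauca-6,8-dien-8-olate | CC(C)[C@]1(O[Si](CC)(CC)CC)CC[C@]2(C)CC=C([O-])C=C[C@H]21.[K+] | intermediate (not isolated)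
15 | 4β-(triethylsilyloxy)-14-nordauca-6,8-dien-8-yl trifluoromethanesulfonate | CC(C)[C@]1(O[Si](CC)(CC)CC)CC[C@]2(C)CC=C(OS(=O)(=O)C(F)(F)F)C=C[C@H]21 | intermediate
16 | methylmagnesium bromide | C[Mg]Br | starting material
17 | 4β-(triethylsilyloxy)dauca-6,8-diene | CC(C)[C@]1(O[Si](CC)(CC)CC)CC[C@]2(C)CC=C(C)C=C[C@H]21 | intermediate
18 | oxygen | O=O | starting material
19 | 6α,9α-epidioxy-4β-(triethylsilyloxy)dauc-7-ene | CC(C)[C@]1(O[Si](CC)(CC)CC)CC[C@]2(C)C[C@@H]3OO[C@@H](C=C3C)[C@H]21 | intermediate
20 | 4β-(triethylsilyloxy)dauc-7-ene-6α,9α-diol | CC(C)[C@]1(O[Si](CC)(CC)CC)CC[C@]2(C)C[C@H](O)C(C)=C[C@H](O)[C@H]21 | intermediate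
21 | 9α-(tert-butyldimethylsilyloxy)-4β-(triethylsilyloxy)dauc-7-en-6α-ol | CC(C)[C@]1(O[Si](CC)(CC)CC)CC[C@]2(C)C[C@H](O[Si](C)(C)C(C)(C)C)C(C)=C[C@H](O)[C@H]21 | intermediate
22 | 4-(benzyloxy)benzoyl chloride | O=C(Cl)c1ccc(OCc2ccccc2)cc1 | starting material
23 | 9α-(tert-butyldimethylsilyloxy)-4β-(triethylsilyloxy)dauc-7-en-6α-yl 4-(benzyloxy)benzoate | CC(C)[C@]1(O[Si](CC)(CC)CC)CC[C@]2(C)C[C@H](O[Si](C)(C)C(C)(C)C)C(C)=C[C@H](OC(=O)c3ccc(OCc4ccccc4)cc3)[C@H]21 | intermediate
24 | 9α-(tert-butyldimethylsilyloxy)-7β,8β-epoxy-4β-(triethylsilyloxy)daucan-6α-yl 4-(benzyloxy)benzoate | CC(C)[C@]1(O[Si](CC)(CC)CC)CC[C@]2(C)C[C@H](O[Si](C)(C)C(C)(C)C)[C@@]3(C)O[C@H]3[C@H](OC(=O)c4ccc(OCc5ccccc5)cc4)[C@H]21 | intermediate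
25 | 9α-(tert-butyldimethylsilyloxy)-7β,8α-dihydroxy-4β-(triethylsilyloxy)daucan-6α-yl 4-(benzyloxy)benzoate | CC(C)[C@]1(O[Si](CC)(CC)CC)CC[C@]2(C)C[C@H](O[Si](C)(C)C(C)(C)C)[C@](C)(O)[C@@H](O)[C@H](OC(=O)c3ccc(OCc4ccccc4)cc3)[C@H]21 | intermediate
26 | 9α-(tert-butyldimethylsilyloxy)-8α-hydroxy-7-oxo-4β-(triethylsilyloxy)daucan-6α-yl 4-(benzyloxy)benzoate | CC(C)[C@]1(O[Si](CC)(CC)CC)CC[C@]2(C)C[C@H](O[Si](C)(C)C(C)(C)C)[C@](C)(O)C(=O)[C@H](OC(=O)c3ccc(OCc4ccccc4)cc3)[C@H]21 | intermediate
27 | 4β,8α,9α-trihydroxy-7-oxodaucan-6α-yl 4-(benzyloxy)benzoate | CC(C)[C@]1(O)CC[C@]2(C)C[C@H](O)[C@](C)(O)C(=O)[C@H](OC(=O)c3ccc(OCc4ccccc4)cc3)[C@H]21 | intermediate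
28 | 4β,8α,9α-trihydroxy-7-oxodaucan-6α-yl 4-hydroxybenzoate (CNP0241001.1) | CC(C)[C@]1(O)CC[C@]2(C)C[C@H](O)[C@](C)(O)C(=O)[C@H](OC(=O)c3ccc(O)cc3)[C@H]21 | target

## Step count and least certain steps

Total steps: 19. Longest linear sequence: 19 steps (1 → 28); compounds 5, 10, 16, 18 and 22 are purchased.

**Step 11 (key step).** The most likely failures are diversion into the ene pathway (abstraction of an allylic hydrogen at C5, C10 or the C8 methyl, giving hydroperoxides) and erosion of facial selectivity, because the C4 isopropyl group lies on the α face close to C6. Fallback, from 17 back to the route at 23: the two oxygens are introduced one after the other. Peracid epoxidation of the more electron-rich trisubstituted C8=C9 bond of 17 should give the 8α,9α-epoxide F1. Pd(PPh3)4-catalysed 1,4-opening of this vinyl epoxide by 4-(benzyloxy)benzoic acid (net syn addition through the π-allyl complex of zerovalent palladium) should give the 9α-hydroxy 6α-ester F2. Silylation of F2 as in step 13 gives 23. This avoids the ene pathway but relies on the same steric bias for the α face.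

**Step 3.** The most likely failure is poor or reversed facial selectivity at C1, because the silyloxy and isopropyl groups on C4 compete in shielding the two faces; 1,2-addition is a lesser concern. Fallback, from 4 back to the route at 17: control is moved from C4 to a reagent-set carbinol. Allylboration of 4 with B-allyldiisopinocampheylborane (the antipode chosen to give the carbinol shown) should give the homoallylic alcohol F3. Anionic oxy-Cope rearrangement (KH, 18-crown-6, THF) through a chair transition state with the alkoxide pseudo-equatorial should relay the C6 configuration to C1 and give, after protonation and equilibration at C5, the allyl aldehyde F4. Addition of 2-methylallylmagnesium chloride gives the carbinol F5. Ring-closing metathesis with the second-generation Grubbs catalyst forms the trisubstituted C8=C9 bond in the cycloheptenol F6. Mesylation and DBU elimination toward the allylic C7 hydrogens then give diene 17.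

**Step 13.** The most likely failure is insufficient site selectivity between the two allylic hydroxyls (double silylation or silylation at C6). Fallback, from 20 back to the route at 23: both hydroxyls are acylated with excess 22 to the bis-ester F7. Selective methanolysis (K2CO3, MeOH) of the less shielded C9 ester should give the mono-ester F2, which is silylated to 23.

**Step 16.** The most likely failure is participation of the C6 ester carbonyl at C7, or opening through a free cation, either of which would give the C8 epimer. The step also inherits any lack of β selectivity in step 15, and the acid may partly remove the silyl ethers. Fallback, from 23 back to the route at 27: the oxygen on C8 is delivered by a hydroxyl-directed epoxidation and C7 is oxidised through sulfur. Fluoride removes the C9 silyl group of 23 to give the allylic alcohol F2. VO(acac)2 and tBuOOH should give the 7α,8α-epoxy alcohol F8. Thiophenol with Ti(OiPr)4 should open F8 at C7, the carbon remote from the directing hydroxyl, with inversion to the 7β-phenylthio 8α,9α-diol F9. One equivalent of peracid gives the sulfoxide F10. Pummerer rearrangement (trifluoroacetic anhydride, 2,6-lutidine; then aqueous NaHCO3) gives the C7 ketone F11. HF·pyridine then removes the C4 silyl ether to give 27.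

## Further compounds

F1 | step 11 | 8α,9α-epoxy-4β-(triethylsilyloxy)dauc-6-ene | CC(C)[C@]1(O[Si](CC)(CC)CC)CC[C@]2(C)C[C@@H]3O[C@]3(C)C=C[C@H]21
F2 | step 11 | 9α-hydroxy-4β-(triethylsilyloxy)dauc-7-en-6α-yl 4-(benzyloxy)benzoate | CC(C)[C@]1(O[Si](CC)(CC)CC)CC[C@]2(C)C[C@H](O)C(C)=C[C@H](OC(=O)c3ccc(OCc4ccccc4)cc3)[C@H]21
F3 | step 3 | 1-[(R)-5-isopropyl-2-methyl-5-(triethylsilyloxy)cyclopent-1-en-1-yl]but-3-en-1-ol (single carbinol epimer as drawn) | CC(C)[C@]1(O[Si](CC)(CC)CC)CCC(C)=C1[C@@H](O)CC=C
F4 | step 3 | 1α-allyl-4α-isopropyl-1β-methyl-4β-(triethylsilyloxy)cyclopentane-5β-carbaldehyde | CC(C)[C@]1(O[Si](CC)(CC)CC)CC[C@](C)(CC=C)[C@H]1C=O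
F5 | step 3 | 1-[1α-allyl-4α-isopropyl-1β-methyl-4β-(triethylsilyloxy)cyclopent-5β-yl]-3-methylbut-3-en-1-ol (C6 epimers) | CC(C)[C@]1(O[Si](CC)(CC)CC)CC[C@](C)(CC=C)[C@H]1C(O)CC(C)=C
F6 | step 3 | 4β-(triethylsilyloxy)dauc-8-en-6-ol (C6 epimers) | CC(C)[C@]1(O[Si](CC)(CC)CC)CC[C@]2(C)CC=C(C)CC(O)[C@H]21
F7 | step 13 | 4β-(triethylsilyloxy)dauc-7-ene-6α,9α-diyl bis[4-(benzyloxy)benzoate] | CC(C)[C@]1(O[Si](CC)(CC)CC)CC[C@]2(C)C[C@H](OC(=O)c3ccc(OCc4ccccc4)cc3)C(C)=C[C@H](OC(=O)c3ccc(OCc4ccccc4)cc3)[C@H]21
F8 | step 16 | 7α,8α-epoxy-9α-hydroxy-4β-(triethylsilyloxy)daucan-6α-yl 4-(benzyloxy)benzoate | CC(C)[C@]1(O[Si](CC)(CC)CC)CC[C@]2(C)C[C@H](O)[C@]3(C)O[C@@H]3[C@H](OC(=O)c4ccc(OCc5ccccc5)cc4)[C@H]21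
F9 | step 16 | 8α,9α-dihydroxy-7β-(phenylthio)-4β-(triethylsilyloxy)daucan-6α-yl 4-(benzyloxy)benzoate | CC(C)[C@]1(O[Si](CC)(CC)CC)CC[C@]2(C)C[C@H](O)[C@](C)(O)[C@@H](Sc3ccccc3)[C@H](OC(=O)c4ccc(OCc5ccccc5)cc4)[C@H]21
F10 | step 16 | 8α,9α-dihydroxy-7β-(phenylsulfinyl)-4β-(triethylsilyloxy)daucan-6α-yl 4-(benzyloxy)benzoate (sulfur epimers) | CC(C)[C@]1(O[Si](CC)(CC)CC)CC[C@]2(C)C[C@H](O)[C@](C)(O)[C@@H](S(=O)c3ccccc3)[C@H](OC(=O)c4ccc(OCc5ccccc5)cc4)[C@H]21
F11 | step 16 | 8α,9α-dihydroxy-7-oxo-4β-(triethylsilyloxy)daucan-6α-yl 4-(benzyloxy)benzoate | CC(C)[C@]1(O[Si](CC)(CC)CC)CC[C@]2(C)C[C@H](O)[C@](C)(O)C(=O)[C@H](OC(=O)c3ccc(OCc4ccccc4)cc3)[C@H]21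
A1 | alternative 1 | 3-ethylidene-5-methyl-1-vinyl-2-oxabicyclo[3.3.0]octane (cis-fused; ethylidene geometry open) | CC=C1C[C@@]2(C)CCC[C@@]2(C=C)O1
A2 | alternative 1 | 1,8-dimethylbicyclo[5.3.0]dec-5-en-9-one (daucane locants) | O=C1C[C@@]2(C)CCCC2=CCC1C
A3 | alternative 2 | (S)-citronellol | OCC[C@@H](C)CCC=C(C)C
A4 | alternative 2 | methyl (S)-8-(tert-butyldimethylsilyloxy)-2-diazo-6-methyl-3-oxooctanoate | COC(=O)C(=[N+]=[N-])C(=O)CC[C@H](C)CCO[Si](C)(C)C(C)(C)C
A5 | alternative 2 | methyl 2-[2-(tert-butyldimethylsilyloxy)ethyl]-2-methyl-5-oxocyclopentane-1-carboxylate | COC(=O)C1C(=O)CC[C@]1(C)CCO[Si](C)(C)C(C)(C)C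
A6 | alternative 3 | keto aldehyde with C9 formyl, C8 methyl ketone, C7 tert-butyldimethylsilyl ether, C6 benzyl ether and C4 triethylsilyl ether | CC(C)[C@]1(O[Si](CC)(CC)CC)CC[C@](C)(CC=O)[C@H]1[C@@H](OCc2ccccc2)[C@H](O[Si](C)(C)C(C)(C)C)C(C)=O
A7 | alternative 3 | bicyclic 8α,9α-diol with C7 tert-butyldimethylsilyl ether, C6 benzyl ether and C4 triethylsilyl ether | CC(C)[C@]1(O[Si](CC)(CC)CC)CC[C@]2(C)C[C@H](O)[C@](C)(O)[C@@H](O[Si](C)(C)C(C)(C)C)[C@H](OCc3ccccc3)[C@H]21
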